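In the early readings of both runs the first product climbs to a plateau within the first day and then sinks slowly, and the meeting had to say what that plateau is.

in all of them: substrate 20 mM
- birch: reagent 16 mM; temperature 90 °C; the very flask that is asked about, followed so far
- elm: reagent 16 mM; temperature 85 °C; run made earlier
- flask: reagent 16.0 mM; temperature 90 °C; time 8.0 d

- birch (time / d: first product / %): 0.417: 33.5; 0.625: 34.2; 0.833: 34.0; 1.25: 33.6; 2.08: 33.0; 3.00: 31.9; 5.00: 30.5
- elm (time / d: first product / %): 0.417: 33.2; 0.625: 36.0; 0.833: 36.0; 1.25: 36.0; 2.08: 36.2; 3.00: 35.1; 5.00: 32.6

(standard deviation of a reading: 0.5 percentage points)

- first product taken out counts as made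
- the analysis behind the earlier runs scatters by 0.5 percentage points, standard deviation
- additions bring no volume worth counting

* first product, in percent of the substrate first charged, at 8.0 d
* what to do for the largest gain in first product; "none" if nothing gains more than 2 percentage points (zeta / gamma / delta / beta / none)
* first product present, with what was taken out counted in, in percent of the substrate first charged, after zeta
* first product present, with what was taken out counted in, in percent of the substrate first charged, after beta

- zeta: at 8.0 d take out 90 % of the first product then present, then wait 8.0 d
- gamma: at 8.0 d add reagent, 50.0 % of the amount charged, then wait 8.0 d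
- delta: at 8.0 d raise the temperature by 25 K, then wait 8.0 d
- beta: change nothing and wait 8.0 d more

The author of the forecast argued that the plateau, 34.0 % in birch at 0.833 d against the 80.0 % of the substrate charged that the reagent allows, and higher in the cooler elm run, “looks like an exothermic equilibrium”. On those grounds the forecast put the first product at 28.2 % now, 23.2 % after beta and 38.7 % after zeta, and chose zeta.

A colleague objected that the same readings suit a limiting reagent, shared between first product and other paths. She divided plateau [first product] by charged [reagent]: 0.425 for birch is the reagent yield, first product formed per reagent charged, and elm gave 0.450. On her reading, first product taken out is not rebuilt, so zeta gains nothing. The added 8.00 mM of reagent should instead make 17 percentage points of first product, provided substrate remains. She accepted the forecast's slow drain and named gamma.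

The flask gives 26.2 % at 8.0 d, 20.9 % after beta and 25.6 % after zeta, which is 13 points below the forecast. The best option is gamma, at 5.8 points against −0.62 points for zeta.

    substrate + reagent → first product + released group (k = 11.0 L mol⁻¹ h⁻¹, Ea = 67.0 kJ mol⁻¹)
    substrate + reagent → other mono adduct + released group (k = 9.70 L mol⁻¹ h⁻¹, Ea = 93.0 kJ mol⁻¹)
    reagent + first product → double product + released group (k = 0.520 L mol⁻¹ h⁻¹, Ea = 73.0 kJ mol⁻¹)
    reagent + other mono adduct → double product + released group (k = 8.10 L mol⁻¹ h⁻¹, Ea = 66.0 kJ mol⁻¹)
    substrate + first product → side product (k = 0.390 L mol⁻¹ h⁻¹, Ea = 67.0 kJ mol⁻¹)
    (constants at 90 °C)

In this flask the reagent's half-life by the step to first product is 0.20 d at 0.0756 d, against 5.8 d for first product by the step to side product. Free reagent stands at 0 % at 8.00 d, with substrate at 18 %. Measured against waiting, gamma brings 11 points, where the reagent yield promised 17 points. For the neighbour flask run at 75 °C, a straight line through the two yields gives a reagent yield of 0.500 at the plateau; computed, the first product of that neighbour stands at 37.3 % of the substrate charged at 8.00 d.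

Readings and results come from a simulation for an exercise; scatter was added.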